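Start from the balance.

| flask | starting material | second substrate | free enzyme | temperature | remark | time |
|---|---|---|---|---|---|---|
| delta | 0.11 M | 0.099 M | 1.8 µM | 40 °C | the very flask that is asked about, followed so far |  |
| gamma | 0.055 M | 0.099 M | 1.8 µM | 46 °C | run made earlier |  |
| flask | 0.11 M | 0.0990 M | 1.8 µM | 40 °C |  | 1.5 h |

| run | time / min | target / % | starting material / % |
|---|---|---|---|
| delta | 4.00 | 9.4 | 82.9 |
| delta | 6.00 | 9.8 | 76.3 |
| delta | 10.0 | 12.1 | 64.0 |
| delta | 15.0 | 13.9 | 50.8 |
| delta | 25.0 | 17.1 | 31.9 |
| delta | 40.0 | 17.8 | 18.2 |
| delta | 50.0 | 19.4 | 13.3 |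
| gamma | 1.00 | 8.2 | 88.2 |
| gamma | 3.00 | 15.4 | 67.8 |
| gamma | 6.00 | 21.5 | 42.1 |
| gamma | 8.00 | 24.7 | 30.1 |
| gamma | 12.0 | 26.7 | 10.9 |
| gamma | 15.0 | 28.0 | 5.6 |
| gamma | 20.0 | 28.4 | 1.5 |

(standard deviation of a reading: 0.5 percentage points)

- cedar: at 1.5 h add free enzyme, 100 % of the amount charged, then wait 25 min
- larch: change nothing and wait 25 min more
- oak: at 1.5 h raise the temperature by 20 K, then wait 25 min
- ash: at 1.5 h add second substrate, 50.0 % of the amount charged, then wait 25 min
- alder: at 1.5 h take out 90 % of the first product then present, then wait 25 min

- target, in percent of the starting material first charged, at 1.5 h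
- the option that brings most further target ("none" if no option brings more than 2 percentage points) (cedar / larch / oak / ash / alder / none)
- target present, in percent of the starting material first charged, after cedar
- target present, in percent of the starting material first charged, after ash

- the volume of additions can be left aside
- steps thought possible: second complex -> free enzyme + target; starting material + free enzyme <-> first complex; target <-> isomer of the product; free enzyme -> unfolded enzyme; second substrate + loaded enzyme <-> second complex; first complex -> loaded enzyme + first product

Where has the starting material gone in delta? At 50.0 min it reads 13.3 %, so 86.7 % has been turned over, yet target reads 19.4 %. The enzyme charge is hardly any of the starting material, so bound forms cannot hold the gap. I put it in isomer of the product.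

Is the ratio more than a passing value? Target over turnover reads 55.0 % at 4.00 min, but 21.8 % at 40.0 min and 22.4 % at 50.0 min. So it falls and then stays nearly constant. That is what I freeze: the target share, [target] divided by the [starting material] turned over, at one temperature, once the isomers have caught up. This is thermodynamic control. Gamma, at 46 °C and with half of delta's starting material, reads 28.8 %, a higher share. Two settings differ, but I expect a ratio of two isomers to follow the temperature and not the charge, so I read this as heat favouring target.

Where does turnover stop? Second substrate is the limiting reagent: 0.0990 M against 0.11 M allows 90.0 %. Delta already stands at 86.7 %, so by 1.5 h I take the turnover as having reached the allowance, and target is share times allowance, 20.1 %. The share is a reading, so this estimate carries the scatter of 0.5 percentage points on target.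

And the options? Cedar, larch and alder leave allowance and share as they are, so I expect about 20.1 % after each. Ash lifts the allowance to the whole charge, giving 22.4 %, a gain of 2.2 points. Oak moves the share itself: gamma's share times the allowance gives 25.9 %, and a rise of 20 K from 40 °C goes past gamma's temperature. I choose oak.

The forecast says 19.1 % (18.2 % to 20 %), 19.2 % after cedar (18.3 % to 20.3 %), 20.8 % after ash (19.6 % to 22 %) and oak, holding that “target must be isomerising”.

The flask gives 19.1 %, 19.1 % after cedar and 21.3 % after ash. The best option is oak, which brings 24 points, against 2.1 points for ash. My 20.1 % stands a little above the flask's value.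

    second complex → free enzyme + target (k = 150 /s, Ea = 65.0 kJ/mol)
    starting material + free enzyme ⇌ first complex (K = 2.40 /M, k = 17000 /M/s, Ea = 10.0 kJ/mol, ΔH = −1.00 kJ/mol)
    target ⇌ isomer of the product (K = 3.70, k = 0.00710 /s, Ea = 84.0 kJ/mol, ΔH = −53.0 kJ/mol)
    free enzyme → unfolded enzyme (k = 2.30 × 10⁻⁵ /s, Ea = 250 kJ/mol)
    second substrate + loaded enzyme ⇌ second complex (K = 5.40 /M, k = 6.40 × 10⁵ /M/s, Ea = 22.0 kJ/mol, ΔH = 15.0 kJ/mol)
    first complex → loaded enzyme + first product (k = 1400 /s, Ea = 50.0 kJ/mol)
    (constants at 40 °C)

Take away the isomerisation and this flask holds 89.9 % target instead of 19.1 %. With the flask's own turnover, 89.9 %, the share gives 20.1 %. Now the neighbour with 0.19 M of starting material, same second substrate, same temperature: the allowance is 52.1 %, so the share gives 11.7 %. That neighbour flask computes to 11.1 %.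

(The earlier runs and the new flask come from a simulation for substances that don't exist; scatter was added.)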